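**Strategy**

Indane numbering: C1 carries the 2-methylbutanoate, C2 is the ketone, C3 the hydroxyethyl group (carbinol C1′), C3a/C7a the ring fusion, C4 the isopropyl group, C6 the enoate, C7 the methylene. C7 and C1′ both sit at carbonyl level in a 1,5-relationship spanning the C7a–C3a bond, and the C2 ketone flanks C3, so both rings are cut at C7a–C3a and C3–C2. One base-mediated Michael–Claisen sequence on the acyclic keto-enone ester methyl (7R,8E)-4,10-dioxo-7-(propan-2-yl)undec-8-enoate should close the cyclohexanone, then the cyclopentanone, and relay its single catalyst-set centre (C4) to C3a, C7a and C3; later steps only adjust C7, C1′, C1 and C6.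

Key step: step 4

Remark on the chemistry: the aldehyde Michael addition needs the (R)-configured prolinol silyl ether to give the (7R) centre, and acids 16 and 19 are assumed to be purchased as single isomers.

**Route**

Step 1
Reactants: 1 methyl 4-chloro-4-oxobutanoate; 2 tributyl(vinyl)stannane
Product: 3 methyl 4-oxohex-5-enoate
Conditions: PdCl(CH2Ph)(PPh3)2 (1 mol %), CHCl3, 60 °C
Reagents that add atoms: none
Why: Stille acylation: oxidative addition of the acyl chloride to palladium, vinyl transfer from tin and reductive elimination should give the vinyl ketone under neutral conditions that spare the methyl ester.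

Step 2
Reactants: 3 methyl 4-oxohex-5-enoate; 4 3-methylbutanal
Product: 5 methyl (7R)-7-formyl-8-methyl-4-oxononanoate
Conditions: (R)-2-[diphenyl(trimethylsilyloxy)methyl]pyrrolidine (5 mol %), ethyl 3,4-dihydroxybenzoate (20 mol %), neat, 4 °C; crude 5 taken on at once
Reagents that add atoms: none
Why: Enamine-mediated organocatalytic Michael addition of an aldehyde to a vinyl ketone: the E-enamine of 4 is shielded on one face by the diphenyl(silyloxy)methyl group, so the hydrogen-bond-activated enone should be attacked from the open face, which with the (R)-catalyst sets the (7R) centre (the later C4), and the mild conditions should not trigger aldol closure of the δ-keto aldehyde.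

Step 3
Reactants: 5 methyl (7R)-7-formyl-8-methyl-4-oxononanoate; 6 1-(triphenylphosphoranylidene)propan-2-one
Product: 7 methyl (7R,8E)-4,10-dioxo-7-(propan-2-yl)undec-8-enoate
Conditions: CH2Cl2, rt → 40 °C
Reagents that add atoms: none
Why: Wittig olefination with a stabilised ylide, which should react only at the aldehyde (neither the ketone nor the ester), give the E-enone and be neutral enough to leave the α-branched stereocentre untouched.

Step 4
Reactants: 7 methyl (7R,8E)-4,10-dioxo-7-(propan-2-yl)undec-8-enoate
Product: 9 (3R,3aR,4R,7aS)-3-acetyl-4-(propan-2-yl)octahydro-1H-indene-2,7-dione, via Michael adduct keto ester 8 (not isolated)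
Conditions: KOt-Bu (0.2 equiv), THF/t-BuOH, −20 °C; then KOt-Bu (2.0 equiv), 0 °C → rt; AcOH
Reagents that add atoms: none
Why: tert-Butoxide reversibly enolises the C7 ketone (chain C4), and only the enolate towards C7a (chain C3) can reach the enone, adding to C3a (chain C8) to give 8; the C3 carbon (chain C9), now α to the acetyl group, is then acylated by the methyl ester, methoxide leaves, and the β-diketone is held as its potassium enolate, which makes the sequence irreversible. The closest known reaction type is the base-mediated intramolecular Michael addition followed by a Claisen (Dieckmann-type) condensation, as in classical syntheses of cyclic β-diketones. The cyclohexanone closes in a 6-(enolendo)-exo-trig mode and the cyclopentanone in a 5-(enolexo)-exo-trig mode. C3a is set against the existing C4 centre by a chair transition state with the isopropyl group and the enone arm both equatorial, so the new C3a substituent is anti to isopropyl; C7a (α to the C7 ketone) and C3 (between two carbonyls) stay epimerisable and should settle in the trans-fused arrangement with all ring substituents equatorial or pseudo-equatorial. The step needs one productive enolate out of three enolisable sites and an intact C4 centre: the enolate towards C6 could only close a four-membered ring, aldol closures from the acetyl methyl or C6 give bridged or medium rings and are reversible, the competing Dieckmann closure of the γ-keto ester to a cyclopentane-1,3-dione is slow at this temperature, and the enone is consumed with only catalytic alkoxide present so that the full equivalent of base meets a substrate that no longer has a γ-hydrogen.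

Step 5
Reactants: 9 (3R,3aR,4R,7aS)-3-acetyl-4-(propan-2-yl)octahydro-1H-indene-2,7-dione
Product: 11 (3R,3aR,4R,7aS)-3-acetyl-7-methylidene-4-(propan-2-yl)octahydro-2H-inden-2-one, via potassium diketone enolate 10 (not isolated)
Conditions: KOt-Bu (1.05 equiv), THF, 0 °C; then Ph3P=CH2 (2.5 equiv, from Ph3PCH3Br and KOt-Bu), 0 → 45 °C; AcOH
Reagents that add atoms: methyltriphenylphosphonium bromide, C[P+](c1ccccc1)(c1ccccc1)c1ccccc1.[Br-]
Why: Wittig methylenation: the acidic β-diketone is first stored as its potassium enolate 10, which is inert to the ylide, so methylidenetriphenylphosphorane should attack only the C7 ketone, and any base-induced epimerisation at C7a before olefination should funnel to the more stable trans fusion, which the new alkene then locks.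

Step 6
Reactants: 11 (3R,3aR,4R,7aS)-3-acetyl-7-methylidene-4-(propan-2-yl)octahydro-2H-inden-2-one
Product: 12 (3R,3aR,4R,7aS)-3-[(1S)-1-hydroxyethyl]-7-methylidene-4-(propan-2-yl)octahydro-2H-inden-2-one
Conditions: Zn(BH4)2 (0.6 equiv), Et2O, −78 → −30 °C; aq NH4Cl
Reagents that add atoms: none
Why: Chelation-controlled hydride reduction: Zn(BH4)2 binds the two carbonyl oxygens in a six-membered chelate, hydride should add to the unhindered methyl ketone (addition at C2 would add eclipsing strain to the cyclopentanone) from the chelate face opposite the C3–C3a bond to give the syn (3R,1′S) β-hydroxy ketone, with C3 free to equilibrate through the enol beforehand and low temperature with limited hydride protecting the alkene and the C2 ketone.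

Step 7
Reactants: 12 (3R,3aR,4R,7aS)-3-[(1S)-1-hydroxyethyl]-7-methylidene-4-(propan-2-yl)octahydro-2H-inden-2-one
Product: 13 (3R,3aR,4R,7aS)-3-[(1S)-1-{[tert-butyl(dimethyl)silyl]oxy}ethyl]-7-methylidene-4-(propan-2-yl)octahydro-2H-inden-2-one
Conditions: TBSOTf, 2,6-lutidine, CH2Cl2, −78 °C
Reagents that add atoms: tert-butyldimethylsilyl trifluoromethanesulfonate, CC(C)(C)[Si](C)(C)OS(=O)(=O)C(F)(F)F
Why: Silylation of a hindered secondary alcohol with a silyl triflate and a non-nucleophilic pyridine base, conditions that are fast at −78 °C and too mild for retro-aldol cleavage or β-elimination of the β-hydroxy ketone.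

Step 8
Reactants: 13 (3R,3aR,4R,7aS)-3-[(1S)-1-{[tert-butyl(dimethyl)silyl]oxy}ethyl]-7-methylidene-4-(propan-2-yl)octahydro-2H-inden-2-one
Product: 15 (1S,3R,3aR,4R,7aS)-3-[(1S)-1-{[tert-butyl(dimethyl)silyl]oxy}ethyl]-1-hydroxy-7-methylidene-4-(propan-2-yl)octahydro-2H-inden-2-one, via potassium C1 enolate 14 (not isolated)
Conditions: KN(SiMe3)2, THF, −78 °C; then 2-(benzenesulfonyl)-3-phenyloxaziridine, −78 °C; AcOH
Reagents that add atoms: 2-(benzenesulfonyl)-3-phenyloxaziridine, O=S(=O)(c1ccccc1)N1OC1c1ccccc1
Why: Enolate hydroxylation with an N-sulfonyloxaziridine: the hindered amide base should remove a proton from the C1 methylene and not from the tertiary, shielded C3–H, and the oxidant should approach the enolate from the α-face (cis to H7a) since the β-face of C1 is screened by the exocyclic methylene, which lies nearly eclipsed with the C7a–C1 bond, and by the axial H3a and the C3 side chain, giving the (1S) alcohol.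

Step 9
Reactants: 15 (1S,3R,3aR,4R,7aS)-3-[(1S)-1-{[tert-butyl(dimethyl)silyl]oxy}ethyl]-1-hydroxy-7-methylidene-4-(propan-2-yl)octahydro-2H-inden-2-one; 16 (2R)-2-methylbutanoic acid
Product: 17 (1R,3R,3aR,4R,7aS)-3-[(1S)-1-{[tert-butyl(dimethyl)silyl]oxy}ethyl]-7-methylidene-2-oxo-4-(propan-2-yl)octahydro-1H-inden-1-yl (2R)-2-methylbutanoate
Conditions: PPh3, DIAD, THF, 0 °C → rt
Reagents that add atoms: none
Why: Mitsunobu esterification: the α-ketol is activated as its alkoxyphosphonium ion and displaced by the carboxylate in an SN2 reaction accelerated by the adjacent carbonyl, which inverts C1 to the required (1R) configuration, leaves the stereocentre of the acid untouched and has no anti-periplanar hydrogen for elimination because H7a is syn to the leaving group.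

Step 10
Reactants: 17 (1R,3R,3aR,4R,7aS)-3-[(1S)-1-{[tert-butyl(dimethyl)silyl]oxy}ethyl]-7-methylidene-2-oxo-4-(propan-2-yl)octahydro-1H-inden-1-yl (2R)-2-methylbutanoate
Product: 18 (1R,3R,3aR,4R,6S,7aS)-3-[(1S)-1-{[tert-butyl(dimethyl)silyl]oxy}ethyl]-6-hydroxy-7-methylidene-2-oxo-4-(propan-2-yl)octahydro-1H-inden-1-yl (2R)-2-methylbutanoate
Conditions: SeO2 (0.5 equiv), t-BuOOH (3 equiv), CH2Cl2, rt
Reagents that add atoms: selenium dioxide (transfers the oxygen), O=[Se]=O; tert-butyl hydroperoxide (restores it), CC(C)(C)OO
Why: Allylic oxidation with SeO2 (ene reaction at the terminal CH2 followed by [2,3]-sigmatropic shift of the allylseleninic acid): the C6 methylene should react in preference to the tertiary and crowded C7a–H, the axial α-hydrogen at C6 is the one aligned with the π-system, and oxygen is returned to C6 on that same face to give the axial (6S) alcohol with the exocyclic alkene restored, while the ketone and esters should be inert at room temperature.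

Step 11
Reactants: 18 (1R,3R,3aR,4R,6S,7aS)-3-[(1S)-1-{[tert-butyl(dimethyl)silyl]oxy}ethyl]-6-hydroxy-7-methylidene-2-oxo-4-(propan-2-yl)octahydro-1H-inden-1-yl (2R)-2-methylbutanoate; 19 (2E)-3-methylpent-2-enoic acid
Product: 20 (1R,3R,3aR,4R,6S,7aS)-3-[(1S)-1-{[tert-butyl(dimethyl)silyl]oxy}ethyl]-6-{[(2E)-3-methylpent-2-enoyl]oxy}-7-methylidene-2-oxo-4-(propan-2-yl)octahydro-1H-inden-1-yl (2R)-2-methylbutanoate
Conditions: DCC, 4-(dimethylamino)pyridine (0.3 equiv), CH2Cl2, 0 °C → rt
Reagents that add atoms: none
Why: Steglich esterification: carbodiimide activation with a nucleophilic pyridine catalyst acylates the only free hydroxyl with retention at C6, and avoiding an acid chloride with amine base should prevent vinylketene formation and thus keep the E geometry and conjugation of the enoate.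

Step 12
Reactants: 20 (1R,3R,3aR,4R,6S,7aS)-3-[(1S)-1-{[tert-butyl(dimethyl)silyl]oxy}ethyl]-6-{[(2E)-3-methylpent-2-enoyl]oxy}-7-methylidene-2-oxo-4-(propan-2-yl)octahydro-1H-inden-1-yl (2R)-2-methylbutanoate
Product: 21 (1R,3R,3aR,4R,6S,7aS)-3-[(1S)-1-hydroxyethyl]-6-{[(2E)-3-methylpent-2-enoyl]oxy}-7-methylidene-2-oxo-4-(propan-2-yl)octahydro-1H-inden-1-yl (2R)-2-methylbutanoate (CNP0224363.1)
Conditions: HF·pyridine, pyridine/THF, 0 °C → rt
Reagents that add atoms: none
Why: Fluoride-mediated desilylation under buffered, weakly acidic conditions should release the C1′ hydroxyl without acyl migration, retro-aldol cleavage, ionisation of the allylic ester or epimerisation α to the ketone.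

**Compound list**

1 | methyl 4-chloro-4-oxobutanoate | COC(=O)CCC(Cl)=O | starting material
2 | tributyl(vinyl)stannane | C=C[Sn](CCCC)(CCCC)CCCC | starting material
3 | methyl 4-oxohex-5-enoate | COC(=O)CCC(=O)C=C | intermediate
4 | 3-methylbutanal | CC(C)CC=O | starting material
5 | methyl (7R)-7-formyl-8-methyl-4-oxononanoate | COC(=O)CCC(=O)CC[C@H](C(C)C)C=O | intermediate
6 | 1-(triphenylphosphoranylidene)propan-2-one | CC(=O)C=P(c1ccccc1)(c1ccccc1)c1ccccc1 | starting material
7 | methyl (7R,8E)-4,10-dioxo-7-(propan-2-yl)undec-8-enoate | COC(=O)CCC(=O)CC[C@H](C(C)C)/C=C/C(C)=O | intermediate (key-step precursor)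
8 | methyl 2-[(1S,2R,3R)-6-oxo-2-(2-oxopropyl)-3-(propan-2-yl)cyclohexyl]acetate | O=C1[C@@H](CC(=O)OC)[C@H](CC(C)=O)[C@@H](C(C)C)CC1 | intermediate (not isolated)
9 | (3R,3aR,4R,7aS)-3-acetyl-4-(propan-2-yl)octahydro-1H-indene-2,7-dione (trans-fused; may be partly enolised) | O=C1[C@@H]2[C@H]([C@H](C(C)=O)C(=O)C2)[C@@H](C(C)C)CC1 | intermediate (key-step product)
10 | potassium (3aR,4R,7aS)-3-acetyl-7-oxo-4-(propan-2-yl)-3a,4,5,6,7,7a-hexahydro-1H-inden-2-olate | CC(=O)C1=C([O-])C[C@@H]2C(=O)CC[C@H](C(C)C)[C@@H]12.[K+] | intermediate (not isolated)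
11 | (3R,3aR,4R,7aS)-3-acetyl-7-methylidene-4-(propan-2-yl)octahydro-2H-inden-2-one | C=C1[C@@H]2[C@H]([C@H](C(C)=O)C(=O)C2)[C@@H](C(C)C)CC1 | intermediate
12 | (3R,3aR,4R,7aS)-3-[(1S)-1-hydroxyethyl]-7-methylidene-4-(propan-2-yl)octahydro-2H-inden-2-one | C=C1[C@@H]2[C@H]([C@H]([C@H](C)O)C(=O)C2)[C@@H](C(C)C)CC1 | intermediate
13 | (3R,3aR,4R,7aS)-3-[(1S)-1-{[tert-butyl(dimethyl)silyl]oxy}ethyl]-7-methylidene-4-(propan-2-yl)octahydro-2H-inden-2-one | C=C1[C@@H]2[C@H]([C@H]([C@H](C)O[Si](C)(C)C(C)(C)C)C(=O)C2)[C@@H](C(C)C)CC1 | intermediate
14 | potassium (3R,3aR,4R,7aR)-3-[(1S)-1-{[tert-butyl(dimethyl)silyl]oxy}ethyl]-7-methylidene-4-(propan-2-yl)-3a,4,5,6,7,7a-hexahydro-3H-inden-2-olate | C=C1[C@@H]2[C@H]([C@H]([C@H](C)O[Si](C)(C)C(C)(C)C)C([O-])=C2)[C@@H](C(C)C)CC1.[K+] | intermediate (not isolated)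
15 | (1S,3R,3aR,4R,7aS)-3-[(1S)-1-{[tert-butyl(dimethyl)silyl]oxy}ethyl]-1-hydroxy-7-methylidene-4-(propan-2-yl)octahydro-2H-inden-2-one | C=C1[C@@H]2[C@H]([C@H]([C@H](C)O[Si](C)(C)C(C)(C)C)C(=O)[C@H]2O)[C@@H](C(C)C)CC1 | intermediate
16 | (2R)-2-methylbutanoic acid | CC[C@@H](C)C(=O)O | starting material
17 | (1R,3R,3aR,4R,7aS)-3-[(1S)-1-{[tert-butyl(dimethyl)silyl]oxy}ethyl]-7-methylidene-2-oxo-4-(propan-2-yl)octahydro-1H-inden-1-yl (2R)-2-methylbutanoate | C=C1[C@@H]2[C@H]([C@H]([C@H](C)O[Si](C)(C)C(C)(C)C)C(=O)[C@@H]2OC(=O)[C@H](C)CC)[C@@H](C(C)C)CC1 | intermediate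
18 | (1R,3R,3aR,4R,6S,7aS)-3-[(1S)-1-{[tert-butyl(dimethyl)silyl]oxy}ethyl]-6-hydroxy-7-methylidene-2-oxo-4-(propan-2-yl)octahydro-1H-inden-1-yl (2R)-2-methylbutanoate | C=C1[C@@H]2[C@H]([C@H]([C@H](C)O[Si](C)(C)C(C)(C)C)C(=O)[C@@H]2OC(=O)[C@H](C)CC)[C@@H](C(C)C)C[C@@H]1O | intermediate
19 | (2E)-3-methylpent-2-enoic acid | CC/C(C)=C/C(=O)O | starting material
20 | (1R,3R,3aR,4R,6S,7aS)-3-[(1S)-1-{[tert-butyl(dimethyl)silyl]oxy}ethyl]-6-{[(2E)-3-methylpent-2-enoyl]oxy}-7-methylidene-2-oxo-4-(propan-2-yl)octahydro-1H-inden-1-yl (2R)-2-methylbutanoate | C=C1[C@@H]2[C@H]([C@H]([C@H](C)O[Si](C)(C)C(C)(C)C)C(=O)[C@@H]2OC(=O)[C@H](C)CC)[C@@H](C(C)C)C[C@@H]1OC(=O)/C=C(\C)CC | intermediate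
21 | (1R,3R,3aR,4R,6S,7aS)-3-[(1S)-1-hydroxyethyl]-6-{[(2E)-3-methylpent-2-enoyl]oxy}-7-methylidene-2-oxo-4-(propan-2-yl)octahydro-1H-inden-1-yl (2R)-2-methylbutanoate (CNP0224363.1) | C=C1[C@@H]2[C@H]([C@H]([C@H](C)O)C(=O)[C@@H]2OC(=O)[C@H](C)CC)[C@@H](C(C)C)C[C@@H]1OC(=O)/C=C(\C)CC | target

**Step count**

Total steps: 12. Longest linear sequence: 12 steps (1 and 2 to 21).

**Steps most likely to fail**

Step 6 (reduction of the β-diketone). What may go wrong: hydride addition is not confined to the acetyl carbonyl (attack at C2, or further reduction to the diol), or the enolised diketone is held back as a zinc enolate so that conversion stalls. The fallback sets out again from 11 and replaces the chelating borohydride by a chiral ruthenium hydride: transfer hydrogenation with RuCl(p-cymene)[threo-TsNCH(Ph)CH(Ph)NH2] (whichever enantiomer gives the 1′S alcohol) in HCO2H/NEt3. In this weakly acidic medium the diketone stays neutral, and catalysts of this type are known to reduce the less hindered methyl ketone of a 1,3-diketone and stop at the β-hydroxy ketone. The carbinol configuration would then be fixed by the ligand and not by the substrate. C3 keeps equilibrating through the enol until reduction occurs (dynamic kinetic resolution). The fallback returns to the route at 12 and makes no new compound.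

Step 8 (hydroxylation at C1). What may go wrong: poor or reversed facial selectivity in the enolate oxidation, because a torsional preference for attack anti to the axial H7a competes with the steric bias argued above. The fallback sets out from 13 and keeps the oxidation but changes how the ester is made. Attack on the β-face would give the epimer (1R,3R,3aR,4R,7aS)-3-[(1S)-1-{[tert-butyl(dimethyl)silyl]oxy}ethyl]-1-hydroxy-7-methylidene-4-(propan-2-yl)octahydro-2H-inden-2-one F1, which already has the target configuration at C1. It is esterified with 16 with retention (DCC, 4-(dimethylamino)pyridine, CH2Cl2) in place of the Mitsunobu inversion, and the route is rejoined at 17. A mixture of 15 and F1 would be separated and each epimer taken to 17 by the esterification that suits it, so the two-step sequence is stereoconvergent.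

Step 4 (Michael–Claisen sequence). What may go wrong: loss of configurational purity at C4 through γ-deprotonation of the enone before it has cyclised, or diversion at the Michael stage into reversible bridged aldols so that the Claisen closure stalls. The fallback sets out from 7 and makes the same two bonds in two separate operations with different activation. The six-membered ring is closed by enamine catalysis (pyrrolidine, AcOH, CH2Cl2, rt): the saturated C7 ketone forms the enamine, its C7a terminus adds to the enone in the same 6-exo-trig sense, no alkoxide is present, and 8 is isolated. The Claisen closure is then run on 8 alone with KOt-Bu in THF, where neither an enone nor a γ-hydrogen remains, and the route is rejoined at 9. No new compound arises.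

**Further compounds**

F0 | step 6 | none | none
F1 | step 8 | (1R,3R,3aR,4R,7aS)-3-[(1S)-1-{[tert-butyl(dimethyl)silyl]oxy}ethyl]-1-hydroxy-7-methylidene-4-(propan-2-yl)octahydro-2H-inden-2-one | C=C1[C@@H]2[C@H]([C@H]([C@H](C)O[Si](C)(C)C(C)(C)C)C(=O)[C@@H]2O)[C@@H](C(C)C)CC1
F0 | step 4 | none | none
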